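The runs are calculated on assumed constants; the scatter is artificial.

| flask | starting material | partner | free catalyst | time |
|---|---|---|---|---|
| east | 0.600 M | 0.660 M | 0.0600 M |  |
| south | 0.300 M | 0.360 M | 0.0600 M |  |
| south-west | 0.600 M | 0.660 M | 0.120 M |  |
| north | 0.600 M | 0.660 M | 0.280 M | 140 min |

- east run (time / min: [product] / M): 6.2: 0.0324; 19: 0.0804; 36: 0.1244; 57: 0.1513; 82: 0.1728; 110: 0.1801; 140: 0.1874
- south run (time / min: [product] / M): 6.2: 0.0135; 19: 0.0401; 36: 0.0583; 57: 0.0758; 82: 0.0957; 110: 0.0981; 140: 0.1063
- south-west run (time / min: [product] / M): 6.2: 0.0791; 19: 0.1792; 36: 0.2509; 57: 0.2832; 82: 0.2952; 110: 0.3036; 140: 0.3052

(standard deviation of a reading: 0.002 M)

- Overall: starting material + partner -> product, with free catalyst as catalyst.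
- Constant volume, constant temperature.
- A reading of a species includes what of it is bound.
- An order is taken over about fifteen percent of the charge, up and down.

* order of the initial rate in [free catalyst], near the charge of the east run, the rate being that where two percent of its starting material are product
* product in the north run at 140 min, as a share of the starting material charged

**Balance first.** Hold the balance of starting material: the charge equals what remains, plus product, plus what left by another way. In the east run less starting material is charged than partner, so it is the limiting reagent, yet product flattens near 0.1874 M of 0.600 M. Take this flattening as a second loss of starting material running beside product. Divide the product rate by the loss rate, and time drops out; call product over what left the odds, with little starting material remaining.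

**Two extremes.** With loss far slower than product formation, the share of the charge made into product tends to one. With loss far faster, the share stays small and goes with active catalyst. The flask lies between, since the plateaus are partial and rise with catalyst. Odds proportional to active catalyst reach both ends, so commit to that rule at one fixed charge of starting material and partner.

**Active catalyst.** Extrapolate the first two intervals to zero time: 0.00571 M/min in the east run and 0.0144 M/min in the south-west run. That ratio of 2.52 for 2.00 times the charge reads as a fixed amount z withheld from c(free catalyst), with z = 0.0205 M. The order near the east charge is then c/(c − z), or 1.52.

**North reckoned.** Active catalyst is 0.0995 M in the south-west run, whose odds at 140 min give 10.4 /M: this is the odds per active catalyst. The north run has 0.260 M active, so its odds are 2.70 and its share is 73.0%.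

The forecast differs from this reckoning in both numbers: it gives an order of 1.35 from early rates, saying “Doubling the catalyst therefore gives about 2.5 times the rate”, and a north share of 77% from the negative logarithm of the unconverted share, scaled as a power of catalyst and extrapolated to the north charge.

**The result.** The flask gives an order of 1.7 and a north share of 75.2%.

    free catalyst + starting material ⇌ catalyst-substrate complex, settled at all times (5.010 /M)
    catalyst-substrate complex + partner ⇌ ternary complex, settled at all times (0.2720 /M)
    ternary complex → product + free catalyst (1.374 /min)
    free catalyst + impurity → spent catalyst
    2 starting material → homo dimer (0.1044 /M/min)

**Rule again.** Where the same amount of product has been made, the south-west run goes at 2.7 times the rate of the east run. The north share means odds of 3.03, or 11.7 /M per active catalyst, beside the 10.4 /M carried from the south-west run. With 0.0395 M active in the east run, that carried value gives a share of 29.1%, and the east reading at 140 min is 31.2%.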